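Retrosynthetic overview
1. Hernanol ⇒ (4R)-lactol. The lactone C=O comes from hydride-transfer dehydrogenation of the hemiacetal on the free phenol, and C8 is fixed last by equilibration to the trans lactone.
2. Lactol ⇒ open γ-hydroxy aldehyde (C9 = CHO, C9′ = CH2OH), which closes by itself (O9′–C9 bond). This oxolane is the only ring made, first as lactol and then as lactone, as in the seco-diol → lactol → lactone dehydrogenase sequence. C9 is delivered at the aldehyde level because an unsymmetrical diol cannot be oxidised regioselectively.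
3. Hydroxy aldehyde ⇒ 2,3-dibenzylsuccinic derivative (C9′ imide, C9 Weinreb amide, phenol pivalate), unmasked by LiAlH4 in one operation.
4. Succinate ⇒ C8–C8′ one-electron oxidative heterocoupling of two saturated C6C3 enolates, from dihydroferulic acid and 3-(3,4,5-trimethoxyphenyl)propanoic acid. The oxazolidinone on the guaiacyl half plays the dirigent role and sets C8′.

Assumption: lignan numbering is used (C7–C9 = side chain of the trimethoxyphenyl unit, C7′–C9′ = side chain of the guaiacyl unit), and both arylpropanoic acids and the oxazolidinone are taken as catalogue chemicals.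

Step 1
Reactants: 1 3-(4-hydroxy-3-methoxyphenyl)propanoic acid (dihydroferulic acid); 2 (S)-4-benzyl-1,3-oxazolidin-2-one
Product: 4 (S)-4-benzyl-3-{3-[3-methoxy-4-(pivaloyloxy)phenyl]propanoyl}-1,3-oxazolidin-2-one, via O-pivaloylated mixed pivalic anhydride 3 (not isolated)
Conditions: PivCl (2.3 equiv), Et3N (4 equiv), THF, −20 to 0 °C, 1 h; then LiCl (1.1 equiv), 2 (1.0 equiv), rt, 12 h
Reagents that add atoms: pivaloyl chloride, CC(C)(C)C(=O)Cl
Why: Mixed-anhydride N-acylation of an Evans oxazolidinone (LiCl/Et3N variant), in which excess PivCl esterifies the phenol and activates the acid in the same flask, the oxazolidinone attacks the unhindered carbonyl of the mixed anhydride, and no new stereocentre is formed.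

Step 2
Reactants: 5 3-(3,4,5-trimethoxyphenyl)propanoic acid
Product: 7 N-methoxy-N-methyl-3-(3,4,5-trimethoxyphenyl)propanamide, via acyl imidazole 6 (not isolated)
Conditions: CDI (1.1 equiv), CH2Cl2, rt, 1 h; then MeNH(OMe)·HCl (1.3 equiv), rt, 12 h
Reagents that add atoms: N,O-dimethylhydroxylamine hydrochloride, CNOC.Cl; 1,1'-carbonyldiimidazole, O=C(n1ccnc1)n1ccnc1 (its imidazolyl group is carried only by 6)
Why: CDI-mediated amidation (Weinreb amide synthesis) through the acyl imidazole, which installs the group that later stops hydride reduction at the aldehyde level; no stereocentre is formed.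

Step 3
Reactants: 4 (S)-4-benzyl-3-{3-[3-methoxy-4-(pivaloyloxy)phenyl]propanoyl}-1,3-oxazolidin-2-one; 7 N-methoxy-N-methyl-3-(3,4,5-trimethoxyphenyl)propanamide
Product: 10 (3R)-4-[(S)-4-benzyl-2-oxo-1,3-oxazolidin-3-yl]-N-methoxy-N-methyl-3-[3-methoxy-4-(pivaloyloxy)benzyl]-4-oxo-2-(3,4,5-trimethoxybenzyl)butanamide (C2 epimer mixture), via imide lithium Z-enolate 8 (not isolated), via amide lithium Z-enolate 9 (not isolated)
Conditions: 4 (1.0 equiv) + 7 (1.5 equiv), LiN(i-Pr)2 (LDA, commercial solution, 2.6 equiv), THF, −78 °C, 30 min; then Fe(acac)3 (2.6 equiv) in THF, −78 °C to rt, 1 h; chromatography (removes homodimers and minor 8′S isomers)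
Reagents that add atoms: none
Why: Proposed new method: oxidative enolate heterocoupling in which trivalent iron takes one electron from each of two different lithium enolates held in a mixed aggregate, the more electron-rich amide enolate 9 giving an α-carbamoyl radical that is captured by the chelated Z-enolate 8 on the face away from the C4 benzyl group (this sets C8′ as R, while C8 forms as a harmless epimer mixture corrected in step 5); the closest known reaction type is the Fe(acac)3- or Cu(2-ethylhexanoate)2-mediated heterocoupling of N-acyloxazolidinone enolates with ester and ketone enolates, and only the Weinreb amide partner is new.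

Step 4
Reactants: 10 (3R)-4-[(S)-4-benzyl-2-oxo-1,3-oxazolidin-3-yl]-N-methoxy-N-methyl-3-[3-methoxy-4-(pivaloyloxy)benzyl]-4-oxo-2-(3,4,5-trimethoxybenzyl)butanamide
Product: 12 (4R)-4-(4-hydroxy-3-methoxybenzyl)-3-(3,4,5-trimethoxybenzyl)oxolan-2-ol (mixture at C2 and C3), via open-chain hydroxy aldehyde 11 (not isolated)
Conditions: LiAlH4 (3 equiv), THF, −78 °C, 30 min, then 0 °C, 45 min; cold aq. potassium sodium tartrate (KNaC4H4O6)
Reagents that add atoms: none
Why: Chemodifferentiating hydride reduction in which the Weinreb amide reacts first and stops as its chelated tetrahedral aluminate (aldehyde level), the imide undergoes reductive auxiliary cleavage to the primary alcohol and the aryl pivalate is cleaved, so that work-up releases γ-hydroxy aldehyde 11, which closes by spontaneous 5-exo hemiacetalisation to 12; C8′ is untouched and the new anomeric centre (a mixture) is erased in step 5.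

Step 5
Reactants: 12 (4R)-4-(4-hydroxy-3-methoxybenzyl)-3-(3,4,5-trimethoxybenzyl)oxolan-2-ol
Product: 14 hernanol = (3R,4R)-4-(4-hydroxy-3-methoxybenzyl)-3-(3,4,5-trimethoxybenzyl)oxolan-2-one, via C3-epimeric lactone mixture 13 (not isolated)
Conditions: {[Ph4(η5-C4CO)]2H}Ru2(CO)4(μ-H) (Shvo complex, 2 mol %), acetone, reflux, 6 h; evaporate, then DBU (1.5 equiv), toluene, 80 °C, 4 h; aq. NH4Cl
Reagents that add atoms: none
Why: Oppenauer-type transfer dehydrogenation in which the ruthenium cyclopentadienone complex takes hydride and proton from the hemiacetal in an outer-sphere step and passes them to acetone, a manifold free of one-electron oxidants that leaves the free guaiacyl phenol and both electron-rich rings alone, after which DBU epimerises C8 through the lactone enolate to the thermodynamically preferred trans isomer, so that the fixed 8′R centre dictates 8R.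

Compound list
1 | 3-(4-hydroxy-3-methoxyphenyl)propanoic acid (dihydroferulic acid) | COc1cc(CCC(=O)O)ccc1O | starting material
2 | (S)-4-benzyl-1,3-oxazolidin-2-one | O=C1N[C@@H](Cc2ccccc2)CO1 | starting material
3 | 3-[3-methoxy-4-(pivaloyloxy)phenyl]propanoic pivalic anhydride | COc1cc(CCC(=O)OC(=O)C(C)(C)C)ccc1OC(=O)C(C)(C)C | intermediate
4 | (S)-4-benzyl-3-{3-[3-methoxy-4-(pivaloyloxy)phenyl]propanoyl}-1,3-oxazolidin-2-one | COc1cc(CCC(=O)N2[C@@H](Cc3ccccc3)COC2=O)ccc1OC(=O)C(C)(C)C | intermediate
5 | 3-(3,4,5-trimethoxyphenyl)propanoic acid | COc1cc(CCC(=O)O)cc(OC)c1OC | starting material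
6 | 1-[3-(3,4,5-trimethoxyphenyl)propanoyl]imidazole | COc1cc(CCC(=O)n2ccnc2)cc(OC)c1OC | intermediate
7 | N-methoxy-N-methyl-3-(3,4,5-trimethoxyphenyl)propanamide | COc1cc(CCC(=O)N(C)OC)cc(OC)c1OC | intermediate
8 | lithium Z-enolate of imide 4 | [Li+].COc1cc(C/C=C(\[O-])N2[C@@H](Cc3ccccc3)COC2=O)ccc1OC(=O)C(C)(C)C | intermediate
9 | lithium Z-enolate of Weinreb amide 7 | [Li+].COc1cc(C/C=C(\[O-])N(C)OC)cc(OC)c1OC | intermediate
10 | (3R)-4-[(S)-4-benzyl-2-oxo-1,3-oxazolidin-3-yl]-N-methoxy-N-methyl-3-[3-methoxy-4-(pivaloyloxy)benzyl]-4-oxo-2-(3,4,5-trimethoxybenzyl)butanamide, C2 (= C8) epimer mixture | COc1cc(C[C@@H](C(=O)N2[C@@H](Cc3ccccc3)COC2=O)C(Cc2cc(OC)c(OC)c(OC)c2)C(=O)N(C)OC)ccc1OC(=O)C(C)(C)C | intermediate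
11 | (3R)-4-hydroxy-3-(4-hydroxy-3-methoxybenzyl)-2-(3,4,5-trimethoxybenzyl)butanal, C2 epimer mixture | COc1cc(C[C@@H](CO)C(Cc2cc(OC)c(OC)c(OC)c2)C=O)ccc1O | intermediate
12 | (4R)-4-(4-hydroxy-3-methoxybenzyl)-3-(3,4,5-trimethoxybenzyl)oxolan-2-ol, mixture at C2 and C3 | COc1cc(C[C@H]2COC(O)C2Cc2cc(OC)c(OC)c(OC)c2)ccc1O | intermediate
13 | (4R)-4-(4-hydroxy-3-methoxybenzyl)-3-(3,4,5-trimethoxybenzyl)oxolan-2-one, C3 epimer mixture | COc1cc(C[C@H]2COC(=O)C2Cc2cc(OC)c(OC)c(OC)c2)ccc1O | intermediate
14 | hernanol, (3R,4R)-4-(4-hydroxy-3-methoxybenzyl)-3-(3,4,5-trimethoxybenzyl)oxolan-2-one (trans) | COc1cc(C[C@H]2COC(=O)[C@@H]2Cc2cc(OC)c(OC)c(OC)c2)ccc1O | target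

Total step count: 5
Longest linear sequence: 4 (steps 1, 3, 4, 5)

Three steps most likely to fail

Step 3 (C8–C8′ heterocoupling).
- Risks: homodimers of 4 and 7 may form, the Weinreb enolate may fragment on warming, and the amide base may attack the aryl pivalate.
- Fallback: it sets out from 4 and 7 and returns at 10. Hetero-selectivity becomes structural because one partner is oxidised beforehand.
- Enolate 9 is quenched with CBr4 (THF, −78 °C) to give 2-bromo-N-methoxy-N-methyl-3-(3,4,5-trimethoxyphenyl)propanamide F1.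
- Separately, 4 is converted with TiCl4/i-Pr2NEt (CH2Cl2, 0 °C) into the trichlorotitanium Z-enolate of 4 F2.
- RuCl2(PPh3)3 (5 mol %, 45 °C) then shuttles the bromine atom, so the α-carbamoyl radical from F1 adds to the biradicaloid tetravalent titanium enolate. This redox-catalysed radical alkylation again occurs anti to the benzyl group and gives 10.

Step 4 (one-pot unmasking to the lactol).
- Risks: the tetrahedral aluminate may collapse early, or the lactone may close before the Weinreb amide is reduced. Either leads to over-reduction to the unsymmetrical 1,4-diol, in which C9 and C9′ can no longer be told apart. Endocyclic opening of the auxiliary is a second risk.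
- Fallback: it sets out from 10 and returns at 14. The aldehyde level is given up.
- LiBH4/MeOH (THF, 0 °C) reduces only the imide to (3R)-4-hydroxy-N-methoxy-N-methyl-3-[3-methoxy-4-(pivaloyloxy)benzyl]-2-(3,4,5-trimethoxybenzyl)butanamide F3.
- The alkoxide of F3 displaces the N-methoxy-N-methylamino group and closes (4R)-4-[3-methoxy-4-(pivaloyloxy)benzyl]-3-(3,4,5-trimethoxybenzyl)oxolan-2-one F4 by acyl substitution.
- NaOMe/MeOH followed by aq. HCl removes the pivalate and equilibrates C8, giving 14 directly.

Step 5 (dehydrogenation on the free phenol).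
- Risks: hydrogen transfer is reversible, so a ruthenium hydride could reduce the open form 11 to the diol. Re-oxidation at C9′ would then give the regioisomeric lactone. The phenol may also slow the catalyst.
- Fallback: it sets out from 12 and returns at 13. The open-chain tautomer is oxidised instead of the hemiacetal.
- Lindgren–Pinnick chlorite oxidation (NaClO2, NaH2PO4, sulfamic acid, t-BuOH/H2O) tolerates vanillin-type phenols. It gives (3R)-4-hydroxy-3-(4-hydroxy-3-methoxybenzyl)-2-(3,4,5-trimethoxybenzyl)butanoic acid F5.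
- F5 lactonises with catalytic TsOH in toluene to 13, and the DBU treatment of step 5 then leads to 14.

Further compounds
F1 | step 3 | 2-bromo-N-methoxy-N-methyl-3-(3,4,5-trimethoxyphenyl)propanamide (racemic) | COc1cc(CC(Br)C(=O)N(C)OC)cc(OC)c1OC
F2 | step 3 | trichlorotitanium Z-enolate of 4 | COc1cc(C/C=C(\O[Ti](Cl)(Cl)Cl)N2[C@@H](Cc3ccccc3)COC2=O)ccc1OC(=O)C(C)(C)C
F3 | step 4 | (3R)-4-hydroxy-N-methoxy-N-methyl-3-[3-methoxy-4-(pivaloyloxy)benzyl]-2-(3,4,5-trimethoxybenzyl)butanamide, C2 epimer mixture | COc1cc(C[C@@H](CO)C(Cc2cc(OC)c(OC)c(OC)c2)C(=O)N(C)OC)ccc1OC(=O)C(C)(C)C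
F4 | step 4 | (4R)-4-[3-methoxy-4-(pivaloyloxy)benzyl]-3-(3,4,5-trimethoxybenzyl)oxolan-2-one, C3 epimer mixture | COc1cc(C[C@H]2COC(=O)C2Cc2cc(OC)c(OC)c(OC)c2)ccc1OC(=O)C(C)(C)C
F5 | step 5 | (3R)-4-hydroxy-3-(4-hydroxy-3-methoxybenzyl)-2-(3,4,5-trimethoxybenzyl)butanoic acid, C2 epimer mixture | COc1cc(C[C@@H](CO)C(Cc2cc(OC)c(OC)c(OC)c2)C(=O)O)ccc1O
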